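The route disconnects the C3–C1' bond that joins the chroman stereocentre to ring B. Ring B carries a free hydroxyl on C2', next to C1', which is the pattern an aromatic Claisen rearrangement leaves behind; 2,3-dimethoxyphenol has a single unsubstituted ortho carbon, and this becomes C1'. Heating its (S,E)-pent-3-en-2-yl ether therefore forges C3–C1', sets C3 by 1,3-chirality transfer and unveils the C2' phenol in one operation. The precursor carries ring A as a benzyl-protected ortho-bromoarene on the allyl terminus. The (E)-propenyl group that remains is a latent C2, and ring C is closed later by O1–C8a coupling at the bromide.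

Key step: step 9

Assumption: methyl 3,5-dihydroxy-4-methoxybenzoate (1) is taken as a purchasable material; the ring A bromine is introduced ortho to a free phenol of this symmetric ester because bromination of 3-hydroxy-4,5-dimethoxybenzaldehyde is expected to occur between the hydroxyl and the formyl group, which would place the halogen beside the wrong oxygen.

Step 1
Reactants: 1 methyl 3,5-dihydroxy-4-methoxybenzoate
Product: 2 methyl 3-(benzyloxy)-5-hydroxy-4-methoxybenzoate
Conditions: BnBr (1.0 equiv), K2CO3 (1.0 equiv), DMF, rt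
Reagents that add atoms: benzyl bromide, BrCc1ccccc1
Why: Williamson etherification of a diphenol whose two hydroxyls are equivalent by symmetry, so only one mono-benzyl ether can form, and limiting BnBr leaves it separable from the dibenzyl ether and from recovered 1.

Step 2
Reactants: 2 methyl 3-(benzyloxy)-5-hydroxy-4-methoxybenzoate
Product: 3 methyl 5-(benzyloxy)-2-bromo-3-hydroxy-4-methoxybenzoate
Conditions: NBS (1.0 equiv), i-Pr2NH (10 mol %), CH2Cl2, 0 °C
Reagents that add atoms: N-bromosuccinimide, O=C1CCC(=O)N1Br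
Why: Amine-mediated electrophilic aromatic bromination, in which the N-bromoamine is held by hydrogen bonding to the phenol, should substitute the only free carbon ortho to the hydroxyl (the ortho preference that free 3-hydroxy-4-methoxybenzaldehyde also shows) and not the more crowded carbon beside the benzyloxy group.

Step 3
Reactants: 3 methyl 5-(benzyloxy)-2-bromo-3-hydroxy-4-methoxybenzoate
Product: 4 methyl 5-(benzyloxy)-2-bromo-3,4-dimethoxybenzoate
Conditions: MeI, K2CO3, DMF, rt
Reagents that add atoms: iodomethane, CI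
Why: Williamson O-methylation of the acidic ortho-bromophenol turns the oxygen beside bromine into the future C8 methoxyl, while ester, benzyl ether and aryl bromide are inert to these reagents.

Step 4
Reactants: 4 methyl 5-(benzyloxy)-2-bromo-3,4-dimethoxybenzoate
Product: 5 [5-(benzyloxy)-2-bromo-3,4-dimethoxyphenyl]methanol
Conditions: i-Bu2AlH (2.5 equiv), CH2Cl2, −78 to 0 °C; aq. KNaC4H4O6
Reagents that add atoms: none
Why: Hydride reduction of the ester with i-Bu2AlH should give the benzylic alcohol cleanly and, at low temperature, does not attack the aryl C–Br bond or the benzyl ether.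

Step 5
Reactants: 5 [5-(benzyloxy)-2-bromo-3,4-dimethoxyphenyl]methanol
Product: 6 1-(benzyloxy)-4-bromo-5-(bromomethyl)-2,3-dimethoxybenzene
Conditions: PBr3 (0.4 equiv), CH2Cl2, 0 °C
Reagents that add atoms: phosphorus tribromide, BrP(Br)Br
Why: PBr3 converts the benzylic alcohol through its phosphite ester into the bromide by SN2 displacement under cold conditions that the benzyl ether tolerates.

Step 6
Reactants: 6 1-(benzyloxy)-4-bromo-5-(bromomethyl)-2,3-dimethoxybenzene; 7 (R)-but-3-yn-2-ol
Product: 8 (2R)-5-[5-(benzyloxy)-2-bromo-3,4-dimethoxyphenyl]pent-3-yn-2-ol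
Conditions: CuI (20 mol %), Cs2CO3, MeCN, rt to 40 °C
Reagents that add atoms: none
Why: Copper-catalysed alkynylation, in which the copper acetylide formed from the terminal alkyne and carbonate substitutes the benzylic bromide much faster than the secondary hydroxyl or the aryl bromide can react, and the carbinol stereocentre is not involved.

Step 7
Reactants: 8 (2R)-5-[5-(benzyloxy)-2-bromo-3,4-dimethoxyphenyl]pent-3-yn-2-ol
Product: 9 (2R,3E)-5-[5-(benzyloxy)-2-bromo-3,4-dimethoxyphenyl]pent-3-en-2-ol
Conditions: NaAlH2(OCH2CH2OMe)2 (2 equiv), THF, 0 °C to rt; aq. KNaC4H4O6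
Reagents that add atoms: none
Why: Hydroxyl-directed trans-hydroalumination of the propargylic alcohol and protonolysis on work-up should give only the (E)-allylic alcohol without touching the carbinol centre.

Step 8
Reactants: 9 (2R,3E)-5-[5-(benzyloxy)-2-bromo-3,4-dimethoxyphenyl]pent-3-en-2-ol; 10 2,3-dimethoxyphenol
Product: 11 1-(benzyloxy)-4-bromo-5-[(2E,4S)-4-(2,3-dimethoxyphenoxy)pent-2-en-1-yl]-2,3-dimethoxybenzene
Conditions: PPh3, DIAD, THF, 0 °C to rt
Reagents that add atoms: none
Why: Mitsunobu reaction, in which the phenoxide of 10 displaces the alkoxyphosphonium ion derived from 9 by SN2 with inversion, so the (R) carbinol becomes the (S) aryl ether.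

Step 9
Reactants: 11 1-(benzyloxy)-4-bromo-5-[(2E,4S)-4-(2,3-dimethoxyphenoxy)pent-2-en-1-yl]-2,3-dimethoxybenzene
Product: 13 6-[(2R,3E)-1-[5-(benzyloxy)-2-bromo-3,4-dimethoxyphenyl]pent-3-en-2-yl]-2,3-dimethoxyphenol, via ortho-dienone 12 (not isolated)
Conditions: PhNEt2, 185 °C, argon, sealed tube
Reagents that add atoms: none
Why: Thermal aromatic Claisen rearrangement: a concerted [3,3]-sigmatropic shift through a chair transition state with the ether methyl group pseudo-equatorial breaks the O–C4 bond of the pentenyl chain while C6 of the phenoxy ring bonds to the alkene terminus on the same face, giving dienone 12, which enolises to phenol 13. The closest known reaction type is the rearrangement of enantioenriched secondary (E)-allyl aryl ethers with 1,3-transfer of chirality. No ring is closed; one C–C bond (C3–C1' of the target) and one stereocentre are formed. The new centre is controlled by the (S) ether carbon together with the (E) alkene, which through the suprafacial chair should give the (R) configuration (the later 3S centre) and an (E)-propenyl group. The step needs ortho regioselectivity and faithful chirality transfer: only C6 of the 2,3-dimethoxyphenyl ring bears hydrogen, so only there can the dienone aromatise, whereas attack at the methoxy-bearing C2 is reversible, and the neutral amine solvent disfavours ionisation of the ether.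

Step 10
Reactants: 13 6-[(2R,3E)-1-[5-(benzyloxy)-2-bromo-3,4-dimethoxyphenyl]pent-3-en-2-yl]-2,3-dimethoxyphenol
Product: 14 2-(benzyloxy)-1-[(2R,3E)-1-[5-(benzyloxy)-2-bromo-3,4-dimethoxyphenyl]pent-3-en-2-yl]-3,4-dimethoxybenzene
Conditions: BnBr, K2CO3, DMF, 50 °C
Reagents that add atoms: benzyl bromide, BrCc1ccccc1
Why: Williamson benzylation caps the C2' phenol so that it can neither form a lactol with the aldehyde of step 11 nor compete with the primary alcohol in the ring closure of step 12, and it is removed at the end together with the ring A benzyl group.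

Step 11
Reactants: 14 2-(benzyloxy)-1-[(2R,3E)-1-[5-(benzyloxy)-2-bromo-3,4-dimethoxyphenyl]pent-3-en-2-yl]-3,4-dimethoxybenzene
Product: 17 (2S)-2-[2-(benzyloxy)-3,4-dimethoxyphenyl]-3-[5-(benzyloxy)-2-bromo-3,4-dimethoxyphenyl]propan-1-ol, via diol 15 (not isolated), via aldehyde 16 (not isolated)
Conditions: OsO4 (2 mol %), NaIO4 (3 equiv), 2,6-lutidine, dioxane/H2O, rt; then NaBH4, MeOH, 0 °C
Reagents that add atoms: osmium tetroxide, O=[Os](=O)(=O)=O (delivers the oxygen); sodium periodate, [Na+].[O-]I(=O)(=O)=O (restores it)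
Why: Lemieux–Johnson cleavage (catalytic osmylation to diol 15 and periodate scission) removes the propenyl terminus, and the epimerisable alpha-aryl aldehyde 16 is reduced by NaBH4 in the same flask before it can enolise, so C3 should keep its configuration.

Step 12
Reactants: 17 (2S)-2-[2-(benzyloxy)-3,4-dimethoxyphenyl]-3-[5-(benzyloxy)-2-bromo-3,4-dimethoxyphenyl]propan-1-ol
Product: 18 (3S)-6-(benzyloxy)-3-[2-(benzyloxy)-3,4-dimethoxyphenyl]-7,8-dimethoxy-3,4-dihydro-2H-1-benzopyran
Conditions: Pd(OAc)2 (5 mol %), 2-(di-tert-butylphosphino)-1,1'-binaphthyl (6 mol %), Cs2CO3, PhMe, 80 °C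
Reagents that add atoms: none
Why: Palladium-catalysed intramolecular C–O coupling (Buchwald–Hartwig etherification), in which oxidative addition of zerovalent palladium into the C–Br bond, binding of the alkoxide and reductive elimination (favoured over β-hydride elimination by the bulky phosphine) form the O1–C8a bond of the six-membered ring C without affecting C3.

Step 13
Reactants: 18 (3S)-6-(benzyloxy)-3-[2-(benzyloxy)-3,4-dimethoxyphenyl]-7,8-dimethoxy-3,4-dihydro-2H-1-benzopyran
Product: 19 (3S)-3-(2-hydroxy-3,4-dimethoxyphenyl)-7,8-dimethoxy-3,4-dihydro-2H-1-benzopyran-6-ol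
Conditions: H2 (1 atm), Pd/C (palladium on carbon, 10 wt %), EtOAc/MeOH, rt
Reagents that add atoms: none
Why: Hydrogenolysis over Pd/C should cleave both benzyl aryl ethers to the C6 and C2' phenols, while nothing else in 18 is reducible under these conditions and C3, which bears no benzylic heteroatom, is unaffected.

Compound list
1 | methyl 3,5-dihydroxy-4-methoxybenzoate | COC(=O)c1cc(O)c(OC)c(O)c1 | starting material
2 | methyl 3-(benzyloxy)-5-hydroxy-4-methoxybenzoate | COC(=O)c1cc(O)c(OC)c(OCc2ccccc2)c1 | intermediate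
3 | methyl 5-(benzyloxy)-2-bromo-3-hydroxy-4-methoxybenzoate | COC(=O)c1cc(OCc2ccccc2)c(OC)c(O)c1Br | intermediate
4 | methyl 5-(benzyloxy)-2-bromo-3,4-dimethoxybenzoate | COC(=O)c1cc(OCc2ccccc2)c(OC)c(OC)c1Br | intermediate
5 | [5-(benzyloxy)-2-bromo-3,4-dimethoxyphenyl]methanol | OCc1cc(OCc2ccccc2)c(OC)c(OC)c1Br | intermediate
6 | 1-(benzyloxy)-4-bromo-5-(bromomethyl)-2,3-dimethoxybenzene | BrCc1cc(OCc2ccccc2)c(OC)c(OC)c1Br | intermediate
7 | (R)-but-3-yn-2-ol | C[C@@H](O)C#C | starting material
8 | (2R)-5-[5-(benzyloxy)-2-bromo-3,4-dimethoxyphenyl]pent-3-yn-2-ol | C[C@@H](O)C#CCc1cc(OCc2ccccc2)c(OC)c(OC)c1Br | intermediate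
9 | (2R,3E)-5-[5-(benzyloxy)-2-bromo-3,4-dimethoxyphenyl]pent-3-en-2-ol | C[C@@H](O)/C=C/Cc1cc(OCc2ccccc2)c(OC)c(OC)c1Br | intermediate
10 | 2,3-dimethoxyphenol | COc1cccc(O)c1OC | starting material
11 | 1-(benzyloxy)-4-bromo-5-[(2E,4S)-4-(2,3-dimethoxyphenoxy)pent-2-en-1-yl]-2,3-dimethoxybenzene | C[C@H](Oc1cccc(OC)c1OC)/C=C/Cc1cc(OCc2ccccc2)c(OC)c(OC)c1Br | intermediate (key-step precursor)
12 | 6-[(3E)-1-[5-(benzyloxy)-2-bromo-3,4-dimethoxyphenyl]pent-3-en-2-yl]-2,3-dimethoxycyclohexa-2,4-dien-1-one (keto tautomer of 13; side-chain centre as in 13, ring C6 set by the chair and lost on enolisation) | COC1=C(OC)C(=O)C(C=C1)[C@H](Cc2cc(OCc3ccccc3)c(OC)c(OC)c2Br)/C=C/C | intermediate (not isolated)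
13 | 6-[(2R,3E)-1-[5-(benzyloxy)-2-bromo-3,4-dimethoxyphenyl]pent-3-en-2-yl]-2,3-dimethoxyphenol | COc1ccc([C@H](Cc2cc(OCc3ccccc3)c(OC)c(OC)c2Br)/C=C/C)c(O)c1OC | intermediate (key-step product)
14 | 2-(benzyloxy)-1-[(2R,3E)-1-[5-(benzyloxy)-2-bromo-3,4-dimethoxyphenyl]pent-3-en-2-yl]-3,4-dimethoxybenzene | COc1ccc([C@H](Cc2cc(OCc3ccccc3)c(OC)c(OC)c2Br)/C=C/C)c(OCc2ccccc2)c1OC | intermediate
15 | (4S)-4-[2-(benzyloxy)-3,4-dimethoxyphenyl]-5-[5-(benzyloxy)-2-bromo-3,4-dimethoxyphenyl]pentane-2,3-diol (syn-diol from either alkene face; carbinol centres not specified) | COc1ccc([C@H](Cc2cc(OCc3ccccc3)c(OC)c(OC)c2Br)C(O)C(C)O)c(OCc2ccccc2)c1OC | intermediate (not isolated)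
16 | (2S)-2-[2-(benzyloxy)-3,4-dimethoxyphenyl]-3-[5-(benzyloxy)-2-bromo-3,4-dimethoxyphenyl]propanal | COc1ccc([C@H](Cc2cc(OCc3ccccc3)c(OC)c(OC)c2Br)C=O)c(OCc2ccccc2)c1OC | intermediate (not isolated)
17 | (2S)-2-[2-(benzyloxy)-3,4-dimethoxyphenyl]-3-[5-(benzyloxy)-2-bromo-3,4-dimethoxyphenyl]propan-1-ol | COc1ccc([C@H](Cc2cc(OCc3ccccc3)c(OC)c(OC)c2Br)CO)c(OCc2ccccc2)c1OC | intermediate
18 | (3S)-6-(benzyloxy)-3-[2-(benzyloxy)-3,4-dimethoxyphenyl]-7,8-dimethoxy-3,4-dihydro-2H-1-benzopyran | COc1ccc([C@H]2COc3c(cc(OCc4ccccc4)c(OC)c3OC)C2)c(OCc5ccccc5)c1OC | intermediate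
19 | (3S)-3-(2-hydroxy-3,4-dimethoxyphenyl)-7,8-dimethoxy-3,4-dihydro-2H-1-benzopyran-6-ol | COc1ccc([C@H]2COc3c(cc(O)c(OC)c3OC)C2)c(O)c1OC | target

Total step count: 13. Longest linear sequence: 13 steps (1 to 19); 7 and 10 enter as purchased materials.

Steps most likely to fail

1. Step 9 (Claisen rearrangement). Ionisation of the allyl ether to an ion pair, or passage through a boat transition state, would erode the transfer of configuration. Migration through the methoxy-bearing ortho carbon would carry the allyl group on to the para carbon. Prolonged heating could let the product isomerise further by the abnormal Claisen pathway. The fallback sets out from 9 and returns at 13, making the same C3–C1' bond by copper-mediated anti-SN2' substitution. Alcohol 9 would be esterified (picolinic acid, DCC, DMAP, CH2Cl2) to (2R,3E)-5-[5-(benzyloxy)-2-bromo-3,4-dimethoxyphenyl]pent-3-en-2-yl pyridine-2-carboxylate F1. Phenol 10 would be protected (MOMCl, i-Pr2NEt) as 1,2-dimethoxy-3-(methoxymethoxy)benzene F2. n-BuLi should deprotonate F2 at the only carbon ortho to the acetal oxygen, giving [3,4-dimethoxy-2-(methoxymethoxy)phenyl]lithium F3, and MgBr2·OEt2 converts this into [3,4-dimethoxy-2-(methoxymethoxy)phenyl]magnesium bromide F4. With CuBr·SMe2 in THF at 0 °C, F4 should attack the alkene terminus of F1 anti to the chelating picolinate. Because 9 has the carbinol configuration opposite to that of ether 11, anti attack reaches the same alkene face as the suprafacial rearrangement and should give 1-[(2R,3E)-1-[5-(benzyloxy)-2-bromo-3,4-dimethoxyphenyl]pent-3-en-2-yl]-3,4-dimethoxy-2-(methoxymethoxy)benzene F5. HCl in MeOH then removes the acetal to give 13.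

2. Step 8 (Mitsunobu etherification). Attack of the phenoxide at the remote alkene carbon (SN2'), ionisation of the allylic oxyphosphonium ion with partial loss of configuration, or elimination to the aryl-conjugated diene would lower the purity of the ether. The fallback sets out from 8 and returns at 11, forming the ether bond at the alkyne stage, where no allylic transposition is possible. Mitsunobu reaction of 8 with 10 (PPh3, DIAD, THF) should give, with inversion, 1-(benzyloxy)-4-bromo-5-[(4S)-4-(2,3-dimethoxyphenoxy)pent-2-yn-1-yl]-2,3-dimethoxybenzene F6. Ruthenium-catalysed trans-hydrosilylation ([Cp*Ru(MeCN)3]PF6, (EtO)3SiH, CH2Cl2) would add H and Si anti across the alkyne and give two regioisomeric (Z)-alkenylsilanes: triethoxy[(2Z,4S)-1-[5-(benzyloxy)-2-bromo-3,4-dimethoxyphenyl]-4-(2,3-dimethoxyphenoxy)pent-2-en-3-yl]silane F7 and triethoxy[(2Z,4S)-1-[5-(benzyloxy)-2-bromo-3,4-dimethoxyphenyl]-4-(2,3-dimethoxyphenoxy)pent-2-en-2-yl]silane F8. Protodesilylation of the mixture with retention (CuI, Bu4NF, THF) converges on the (E)-alkene 11.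

3. Step 12 (palladium-catalysed C–O ring closure). Slow oxidative addition at the hindered, electron-rich C–Br bond, or β-hydride elimination from the palladium alkoxide with reduction of the arene, would starve the cyclisation. The fallback sets out from 17 and returns at 18, closing ring C at the sp3 carbon instead. Miyaura borylation of 17 under acetate conditions, where no alkoxide is formed (PdCl2(dppf), B2pin2, KOAc, dioxane, 90 °C), would give (2S)-2-[2-(benzyloxy)-3,4-dimethoxyphenyl]-3-[5-(benzyloxy)-3,4-dimethoxy-2-(4,4,5,5-tetramethyl-1,3,2-dioxaborolan-2-yl)phenyl]propan-1-ol F9. Oxidation (NaBO3·4H2O, THF/H2O) would give 4-(benzyloxy)-6-[(2S)-2-[2-(benzyloxy)-3,4-dimethoxyphenyl]-3-hydroxypropyl]-2,3-dimethoxyphenol F10. Intramolecular Mitsunobu etherification of this phenol onto the primary alcohol (PPh3, DIAD, THF), which does not touch C3, should deliver 18.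

Further compounds
F1 | step 9 | (2R,3E)-5-[5-(benzyloxy)-2-bromo-3,4-dimethoxyphenyl]pent-3-en-2-yl pyridine-2-carboxylate | C[C@@H](OC(=O)c1ccccn1)/C=C/Cc1cc(OCc2ccccc2)c(OC)c(OC)c1Br
F2 | step 9 | 1,2-dimethoxy-3-(methoxymethoxy)benzene | COCOc1cccc(OC)c1OC
F3 | step 9 | [3,4-dimethoxy-2-(methoxymethoxy)phenyl]lithium | COCOc1c([Li])ccc(OC)c1OC
F4 | step 9 | [3,4-dimethoxy-2-(methoxymethoxy)phenyl]magnesium bromide | COCOc1c([Mg]Br)ccc(OC)c1OC
F5 | step 9 | 1-[(2R,3E)-1-[5-(benzyloxy)-2-bromo-3,4-dimethoxyphenyl]pent-3-en-2-yl]-3,4-dimethoxy-2-(methoxymethoxy)benzene | COCOc1c([C@H](Cc2cc(OCc3ccccc3)c(OC)c(OC)c2Br)/C=C/C)ccc(OC)c1OC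
F6 | step 8 | 1-(benzyloxy)-4-bromo-5-[(4S)-4-(2,3-dimethoxyphenoxy)pent-2-yn-1-yl]-2,3-dimethoxybenzene | C[C@H](Oc1cccc(OC)c1OC)C#CCc1cc(OCc2ccccc2)c(OC)c(OC)c1Br
F7 | step 8 | triethoxy[(2Z,4S)-1-[5-(benzyloxy)-2-bromo-3,4-dimethoxyphenyl]-4-(2,3-dimethoxyphenoxy)pent-2-en-3-yl]silane | C[C@H](Oc1cccc(OC)c1OC)/C(=C/Cc1cc(OCc2ccccc2)c(OC)c(OC)c1Br)[Si](OCC)(OCC)OCC
F8 | step 8 | triethoxy[(2Z,4S)-1-[5-(benzyloxy)-2-bromo-3,4-dimethoxyphenyl]-4-(2,3-dimethoxyphenoxy)pent-2-en-2-yl]silane | C[C@H](Oc1cccc(OC)c1OC)/C=C(/Cc1cc(OCc2ccccc2)c(OC)c(OC)c1Br)[Si](OCC)(OCC)OCC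
F9 | step 12 | (2S)-2-[2-(benzyloxy)-3,4-dimethoxyphenyl]-3-[5-(benzyloxy)-3,4-dimethoxy-2-(4,4,5,5-tetramethyl-1,3,2-dioxaborolan-2-yl)phenyl]propan-1-ol | COc1ccc([C@H](Cc2cc(OCc3ccccc3)c(OC)c(OC)c2B4OC(C)(C)C(C)(C)O4)CO)c(OCc5ccccc5)c1OC
F10 | step 12 | 4-(benzyloxy)-6-[(2S)-2-[2-(benzyloxy)-3,4-dimethoxyphenyl]-3-hydroxypropyl]-2,3-dimethoxyphenol | COc1ccc([C@H](Cc2cc(OCc3ccccc3)c(OC)c(OC)c2O)CO)c(OCc5ccccc5)c1OC
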